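The amounts came first. The left-handed substrate was 0.5 of the substrate charged, so I counted it as a fraction of that share.

| flask | left-handed substrate | right-handed substrate | partner | free catalyst | remark | time |
|---|---|---|---|---|---|---|
| theta | 0.20 M | 0.20 M | 2 equiv | 0.1 mol% | the very flask that is asked about, followed so far |  |
| flask | 0.20 M | 0.20 M | 2.00 equiv | 0.1 mol% |  | 8.0 d |

theta run (percent of the left-handed substrate and right-handed substrate together charged)

| time / h | left-handed product / % | left-handed substrate / % |
|---|---|---|
| 10.0 | 29.4 | 20.6 |
| 20.0 | 37.3 | 13.4 |
| 30.0 | 41.0 | 8.9 |
| 60.0 | 43.3 | 6.9 |
| 120 | 43.7 | 5.3 |

(scatter of a reading: 0.5 percentage points)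

- free catalyst is single-handed; left-handed substrate and right-handed substrate are mirror images of each other, charged as a racemate, each of them at the stated concentration
- left-handed product taken out counts as made
- the numbers in the tables scatter by 0.5 percentage points (one standard deviation)
- reactions considered so far: free catalyst + right-handed substrate <-> catalyst intermediate B; partner -> decomposition product; free catalyst + left-handed substrate <-> catalyst intermediate A; partner -> decomposed reagent; 2 free catalyst <-> resting dimer; partner + catalyst intermediate B -> free catalyst + right-handed product; partner + catalyst intermediate A -> free catalyst + left-handed product
- additions bring no volume worth counting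

- south: at 8.0 d add free catalyst, 50.0% of the amount charged, then wait 8.0 d
- north: at 8.0 d add partner, 50.0% of the amount charged, then wait 8.0 d
- south-west: change nothing and wait 8.0 d more
- north-east: at 8.0 d take out 90% of the left-handed product then present, then wait 8.0 d

- left-handed product, in percent of the left-handed substrate and right-handed substrate together first charged, at 8.0 d
- which option adds most left-handed product ("none" when 2 percentage points or less is all one gets) (south / north / south-west / north-east / none)
- left-handed product present, with what was taken out counted in, in percent of the left-handed substrate and right-handed substrate together first charged, after south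
- left-handed product present, with what was taken out counted in, in percent of the left-handed substrate and right-handed substrate together first charged, after north-east

Left-handed product and left-handed substrate still summed to 49.9% at 30.0 h, so the left-handed pool was intact. But the logarithm of the substrate fell by 0.887 in the first 10.0 h, and by 0.264 between 60.0 h and 120 h. In the listed steps the catalyst parks reversibly while the partner decays irreversibly, so I stopped counting in hours and counted in partner.

I defined the partner's purchase as the total logarithmic fall of the left-handed fraction that one charge of partner buys, 2.24. This replaces a curved pseudo-first-order fall by its mean per unit of partner, and it carries the scatter of 0.5 percentage points on a reading of 5.3%.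

So north, at 50.0% of a charge, should buy a further fall of 1.12, which I reckoned as a gain of 3.6 points against a margin of 2 points. The other options add no partner, so I expected nothing from them.

The forecast said 44.4% at 8.0 d, north as best, 44.7% after south and 44.5% after north-east, with a gain of about 3 points for north where I had 3.6 points: “Fresh partner, at half the original dose, restarts the reaction”.

The flask gave 44.4% at 8.0 d, 44.4% after south and 44.4% after north-east, and north was best, adding 5.1 points. The partner, the limiting reagent, stood at 0% at 192 h. Applied to the 5.61% of left-handed substrate that stood then, the purchase of 2.24 gives 3.8 points for north, beside the 5.1 points the flask added.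

    free catalyst + right-handed substrate ⇌ catalyst intermediate B (K = 1.80 M⁻¹, k = 13.0 M⁻¹ s⁻¹)
    partner → decomposition product (k = 5.40 × 10⁻⁸ s⁻¹)
    free catalyst + left-handed substrate ⇌ catalyst intermediate A (K = 13.0 M⁻¹, k = 3.60 M⁻¹ s⁻¹)
    partner → decomposed reagent (k = 1.00 × 10⁻⁵ s⁻¹)
    2 free catalyst ⇌ resting dimer, settled at all times (K = 3700 M⁻¹)
    partner + catalyst intermediate B → free catalyst + right-handed product (k = 0.0490 M⁻¹ s⁻¹)
    partner + catalyst intermediate A → free catalyst + left-handed product (k = 0.130 M⁻¹ s⁻¹)

For the neighbour flask with 3.40 equiv of partner, all else held, the purchase scaled by the charge of partner reckons to a fall of 3.82, and so to 48.9% of left-handed product. That flask gave 49.8%.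

The data stem from a simulated flask on assumed constants; the scatter is artificial.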